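## The problem

Lehualide H (14) is an achiral 2H-pyran-2-one in which every ring carbon is substituted. With the ring numbered O1, C2 (carbonyl), C3, C4, C5, C6, it carries methoxy groups at C3 and C4, a methyl group at C5 and, at C6, an unbranched ten-carbon chain ending in an S-acetyl thiol. There is no stereocentre, so nothing has to be controlled in space and nothing can act as a controlling element; the task is one of regiochemistry and chemoselectivity. Four different substituents must be placed around one small ring. The C5-methyl/C6-alkyl pair corresponds to an unsymmetrical ketone whose two α-positions are both methylene groups of nearly equal acidity, so ordinary enolate chemistry cannot tell them apart. The oxygen at C4 must be methylated in the 2-pyranone sense, although the oxyanion of a 4-hydroxy-2-pyranone is ambident and can also react through the C2 carbonyl oxygen. The thioacetate is cleaved by bases, hydrides and organometallic reagents and binds to late transition metals, so it has to be introduced last. Until then the chain terminus needs a placeholder that survives an organomagnesium reagent, a rhodium catalyst with a silane, and acyl chlorides. The feature that opens the ring to a short synthesis is that C2–C3(OMe)–C4 is a methoxymalonyl unit and O1–C6(chain)=C5(Me) is the enol of an ethyl ketone. The ring can therefore be assembled from two three-atom pieces, with the C3 methoxy group arriving at the correct oxidation level.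

## Retrosynthesis

**C–S bond at the chain terminus.** The first cut removes the thioacetate and leads back to the primary bromide 13. Cutting S–acetyl instead would require a free, oxidation-prone thiol. A terminal alkene as placeholder would not be innocent in the rhodium/silane step that comes earlier. Compound 13 no longer contains the one group that is incompatible with bases and metals. The forward reaction only has to be an SN2 displacement at a primary carbon by a soft sulfur nucleophile that leaves the vinylogous carbonate ring alone.

**O–CH3 bond at C4.** The C4 methoxy group is cut next, giving the 4-hydroxy-2-pyranone 12. Of the two methoxy groups only this one can sensibly be introduced late, because a 4-hydroxy-2-pyranone is what an acylative ring synthesis delivers. The C3 methoxy group has no comparable late-stage entry and must come with the carbon skeleton. The forward reaction has to alkylate O4 rather than the C2 carbonyl oxygen and must tolerate the bromide.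

**C4–C5 and O1–C2 (key disconnection).** Cutting these two bonds divides 12 into the silyl enol ether 7 (O1, C6, C5, the methyl group and the chain) and methoxymalonyl dichloride 10 (C2, C3 with its methoxy group, C4).
- A cut at C3–C4 alone would form one bond and would need an enol ester of defined geometry.
- A cut through C5–C6 would require a metal-mediated union.
- The chosen cut forms two bonds in one base-free operation from two acyclic pieces, through the acyclic 3,5-dioxoacyl chloride 11.

The forward reaction asks that the methyl-bearing enol carbon be acylated and that the enol oxygen then close onto the second acyl chloride. Which α-carbon reacts must already be written into 7.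

**Si–O and C–H bonds of the enol ether.** Enol ether 7 is traced to the vinyl ketone 5 and triethylsilane 6 by formal removal of H–Si from across the O=C–C=C unit. Enolisation of the saturated ethyl ketone would give both regioisomers. Conjugate hydrosilylation places the enol double bond between the former carbonyl carbon and the former vinyl α-carbon by construction. The forward reaction needs 1,4- over 1,2-addition and a catalyst that leaves the alkyl bromide alone.

**Acyl–vinyl bond.** Vinyl ketone 5 is cut between the carbonyl and vinyl carbons into the N-methoxy-N-methylamide 3 and vinylmagnesium bromide 4. Amide 3 comes from 11-bromoundecanoic acid 1 through its acid chloride 2. Acid 1 supplies C6 (its carboxyl carbon) and the whole ten-carbon tether with the bromine already in place. The forward reaction must stop at mono-addition and must not touch the bromide.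

**The malonyl component.** Dichloride 10 is a functional-group interconversion away from methoxymalonic acid 9, which is the saponification product of commercial dimethyl methoxymalonate 8. No carbon–carbon bond is made, and the only demand is mild handling of a diacid that can decarboxylate.

## Roads not taken

**Alternative 1:** The ring is cut at C4–C5 and C6–O1.
- Pieces: (Z)-2,3-dimethoxyprop-2-enoic acid A1 supplies O1, C2, C3 and C4 with both methoxy groups. The conjugated enyne (E)-tert-butyldimethyl(tridec-9-en-11-yn-1-yloxy)silane A2 supplies C5 with its methyl group, C6 and the chain.
- Key step: under [Cp*RhCl2]2 (Cp* = C5Me5) with Cu(OAc)2 as oxidant, the carboxylate would direct trivalent rhodium to the β C–H bond. The alkyne would insert and C6–O1 would form by reductive elimination, giving 6-[(E)-10-(tert-butyldimethylsilyloxy)dec-1-en-1-yl]-3,4-dimethoxy-5-methyl-2H-pyran-2-one A3.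
- Merits: the union is convergent and catalytic. Both methoxy groups are in place from the start, so the ambident O-methylation of the chosen plan is avoided altogether. On that point this road is better.
- Weak points:
  - The C–H bond to be metalated sits on an oxygen-bearing, electron-rich carbon, outside the usual range of α-substituted acrylic acids.
  - A1 must be geometrically pure, with hydrogen cis to the carboxyl group.
  - The orientation of alkyne insertion rests on a preference of the alkenyl group for the position next to oxygen, not on construction.
  - After the key step the alkene must be hydrogenated without touching the pyranone, the silyl ether removed and the alcohol converted to the thioacetate. A2 itself needs several steps.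
- Comparison: the chosen plan is shorter, uses bulk reagents and fixes the C5/C6 regiochemistry unambiguously.

**Alternative 2:** The ring is cut at C5–C6 and O1–C2, with C6 and O1 both coming from carbon monoxide A6.
- Pieces: dimethyl squarate A4 would be converted by methyl addition and chlorination into 4-chloro-2,3-dimethoxy-4-methylcyclobut-2-en-1-one A5.
- Key step: a zerovalent palladium catalyst such as Pd(PPh3)4 would couple A5, A6 and dec-9-en-1-ylzinc bromide A7. The acylated four-membered ring would open thermally and reclose through oxygen to give 6-(dec-9-en-1-yl)-3,4-dimethoxy-5-methyl-2H-pyran-2-one A8. Radical addition of thioacetic acid A9 to the terminal alkene would finish the synthesis.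
- Merits: on paper this is the shortest road, about five steps. Both methoxy groups are again present from the start. In step count and in avoiding the ambident methylation it is better than the chosen plan.
- Weak points, all in the key step:
  - Three components must be joined in the right order with an sp3 zinc reagent that carries β-hydrogens, so direct coupling without carbonyl insertion and β-hydride elimination both compete.
  - The allyl-type palladium intermediate from A5 can react at either terminus.
  - A5 is a sensitive tertiary allylic chloride.
  - A6 needs pressure equipment, and A4 is costly and a strong sensitiser.
- Comparison: the chosen plan sets against this that each of its steps is an established reaction on its own substrate class, and that its regiochemistry does not depend on the outcome of a multicomponent catalytic cycle.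

**Alternative 3:** The ring is cut at C3–C4 only.
- Pieces: the precursor is the enol ester methyl (Z)-3-[(methoxyacetyl)oxy]-2-methyltrideca-2,12-dienoate A10, made by O-acylation of the corresponding β-keto ester.
- Key step: a strong amide base would form the methoxyacetate enolate, which attacks the neighbouring methyl ester in a Dieckmann closure to give 6-(dec-9-en-1-yl)-4-hydroxy-3-methoxy-5-methyl-2H-pyran-2-one A11. O-Methylation and radical addition of A9 would follow.
- Merits: the materials are cheap and the length is comparable to the chosen plan. The terminal alkene is a more robust spectator than a bromide during the basic methylation, which is a real advantage.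
- Weak points:
  - Only one ring bond forms in the key step.
  - A10 must have the acyloxy group cis to the ester, so its geometry has to be controlled.
  - A strong base acting on an enol ester invites acyl transfer and cleavage back to the β-keto ester enolate.
  - The ambident methylation is shared with the chosen plan.
- Comparison: the chosen plan forms both ring bonds in one neutral step and needs no geometrical control, since the geometry of its enol ether is lost on aromatisation. Its bromide allows a direct displacement at the end, at the cost of carrying an electrophile through the methylation.

Key step: step 6

Remark: the target has no stereocentre. Intermediate 11 and the fallback compounds that carry sp3 stereocentres are racemic or diastereomeric mixtures and are written without configuration.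

## Route

Step 1
Reactants: 1 11-bromoundecanoic acid
Product: 3 11-bromo-N-methoxy-N-methylundecanamide, via 11-bromoundecanoyl chloride 2 (not isolated)
Conditions: (COCl)2, DMF (cat.), CH2Cl2, 0 °C → rt; concentrate; then MeNH(OMe)·HCl, pyridine, CH2Cl2, 0 °C → rt
Reagents that add atoms: oxalyl chloride, ClC(=O)C(Cl)=O (the chlorine of 2); N,O-dimethylhydroxylamine hydrochloride, CNOC.Cl
Why: Vilsmeier-type acid chloride formation followed by Schotten–Baumann-type amidation to the Weinreb amide; the primary bromide is inert to both stages, and pyridine is used instead of a trialkylamine so that the acid chloride is not dehydrochlorinated to a ketene.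

Step 2
Reactants: 3 11-bromo-N-methoxy-N-methylundecanamide; 4 vinylmagnesium bromide
Product: 5 13-bromotridec-1-en-3-one
Conditions: THF, −20 → 0 °C; inverse quench into cold 2 M aq. HCl; used promptly
Reagents that add atoms: none
Why: Weinreb ketone synthesis, in which the five-membered magnesium chelate of the tetrahedral adduct holds the carbonyl masked until work-up and so prevents a second addition; a vinyl Grignard reagent does not displace an unactivated primary bromide at this temperature, and the acidic inverse quench keeps the liberated hydroxylamine protonated so that it cannot add to the new enone.

Step 3
Reactants: 5 13-bromotridec-1-en-3-one; 6 triethylsilane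
Product: 7 (Z)-[(13-bromotridec-2-en-3-yl)oxy]triethylsilane
Conditions: RhCl(PPh3)3 (1 mol%), toluene, 50 °C; filtration through Et3N-deactivated silica
Reagents that add atoms: none
Why: Rhodium-catalysed hydrosilylation of an α,β-unsaturated ketone with a monohydrosilane proceeds as a 1,4-addition through the s-cis enone, placing hydrogen on the terminal carbon and silicon on oxygen; the enol double bond is thereby fixed toward the former vinyl carbon, the Z geometry follows from the s-cis delivery (and is of no later consequence), and the alkyl bromide is not touched by monovalent rhodium under these conditions.

Step 4
Reactants: 8 dimethyl 2-methoxymalonate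
Product: 9 2-methoxymalonic acid
Conditions: NaOH (2.1 equiv), H2O/MeOH, 0 °C → rt; then aq. HCl to pH 1 at 0 °C, continuous Et2O extraction, evaporation below 30 °C
Reagents that add atoms: sodium hydroxide, [Na+].[OH-]
Why: Ordinary saponification of a malonic diester by acyl–oxygen cleavage; the α-methoxy group is not a leaving group under these conditions, and the cold work-up avoids decarboxylation of the free diacid.

Step 5
Reactants: 9 2-methoxymalonic acid
Product: 10 2-methoxymalonyl dichloride
Conditions: (COCl)2 (2.5 equiv), DMF (cat.), CH2Cl2, 0 °C → rt; volatiles removed, bulb-to-bulb distillation, used at once
Reagents that add atoms: oxalyl chloride, ClC(=O)C(Cl)=O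
Why: Acid chloride formation through the chloroiminium (Vilsmeier-type) catalyst at or below room temperature; all by-products are gases, so the moisture-sensitive dichloride needs no aqueous handling and the diacid is never heated.

Step 6
Reactants: 7 (Z)-[(13-bromotridec-2-en-3-yl)oxy]triethylsilane; 10 2-methoxymalonyl dichloride
Product: 12 6-(10-bromodecyl)-4-hydroxy-3-methoxy-5-methyl-2H-pyran-2-one, via 3,5-dioxoacyl chloride 11 (not isolated)
Conditions: 10 (1.1 equiv), Et2O, −78 °C → rt, 16 h
Reagents that add atoms: none
Why: The electron-rich enol carbon of 7 is acylated by one acyl chloride of 10 (or by the chlorocarbonyl methoxyketene that 10 forms by loss of hydrogen chloride), silicon leaving as Et3SiCl, which forms C4–C5 and gives the 2-methyl-1,3-diketone 11. The enol oxygen of the chain ketone in 11 then adds to the remaining acyl chloride and expels chloride, a 6-exo-trig addition–elimination that closes O1–C2 (from the ketene form the same bond arises by a six-electron oxa-electrocyclisation), and tautomerisation gives the aromatic 4-hydroxy-2-pyranone 12. The closest known reaction type is the annulation of silyl enol ethers and ketones with malonyl and monosubstituted malonyl dichlorides to give 4-hydroxy-2-pyranones. Because the two acyl carbons of 10 are constitutionally equivalent, C-acylation followed by O-acylation and the reverse order converge on the same ring. No stereocentre is formed: the two sp3 centres of 11 disappear on aromatisation and the Z geometry of 7 is lost. The selectivity required is regiochemical, namely that the methyl-bearing carbon and not the chain methylene becomes C5, and it is secured by the position of the enol double bond in 7, which no base or enolisation step is allowed to move. The methoxy group at C3 and the methyl group at C5 block the second annulation that unsubstituted hydroxypyranones undergo with excess malonyl dichloride, and the primary bromide is inert to acyl chlorides and to the acid released in ether.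

Step 7
Reactants: 12 6-(10-bromodecyl)-4-hydroxy-3-methoxy-5-methyl-2H-pyran-2-one
Product: 13 6-(10-bromodecyl)-3,4-dimethoxy-5-methyl-2H-pyran-2-one
Conditions: Me2SO4 (3 equiv), K2CO3, acetone, rt → 40 °C
Reagents that add atoms: dimethyl sulfate, COS(=O)(=O)OC
Why: O-Alkylation of the vinylogous-acid oxyanion with a hard methylating agent; dimethyl sulfate with K2CO3 in acetone is the combination known to favour methylation at O4 of 4-hydroxy-2-pyranones, and the excess of this much stronger electrophile should outrun alkylation by the primary bromide.

Step 8
Reactants: 13 6-(10-bromodecyl)-3,4-dimethoxy-5-methyl-2H-pyran-2-one
Product: 14 lehualide H, 6-[10-(acetylsulfanyl)decyl]-3,4-dimethoxy-5-methyl-2H-pyran-2-one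
Conditions: KSC(O)CH3 (1.2 equiv), DMF, rt
Reagents that add atoms: potassium thioacetate, CC(=O)[S-].[K+]
Why: SN2 displacement of a primary bromide by the soft, weakly basic thioacetate anion in a dipolar aprotic solvent; the dimethoxypyranone ring is not attacked at room temperature and the thioester is formed in the last step, so it meets no further reagent.

## Compound list

1 | 11-bromoundecanoic acid | OC(=O)CCCCCCCCCCBr | starting material
2 | 11-bromoundecanoyl chloride | ClC(=O)CCCCCCCCCCBr | intermediate (not isolated)
3 | 11-bromo-N-methoxy-N-methylundecanamide | CON(C)C(=O)CCCCCCCCCCBr | intermediate
4 | vinylmagnesium bromide | C=C[Mg]Br | starting material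
5 | 13-bromotridec-1-en-3-one | C=CC(=O)CCCCCCCCCCBr | intermediate
6 | triethylsilane | CC[SiH](CC)CC | starting material
7 | (Z)-[(13-bromotridec-2-en-3-yl)oxy]triethylsilane | C/C=C(/CCCCCCCCCCBr)O[Si](CC)(CC)CC | intermediate
8 | dimethyl 2-methoxymalonate | COC(C(=O)OC)C(=O)OC | starting material
9 | 2-methoxymalonic acid | COC(C(=O)O)C(=O)O | intermediate
10 | 2-methoxymalonyl dichloride | COC(C(Cl)=O)C(Cl)=O | intermediate
11 | 15-bromo-2-methoxy-4-methyl-3,5-dioxopentadecanoyl chloride (mixture of diastereomers and enol forms) | COC(C(Cl)=O)C(=O)C(C)C(=O)CCCCCCCCCCBr | intermediate (not isolated)
12 | 6-(10-bromodecyl)-4-hydroxy-3-methoxy-5-methyl-2H-pyran-2-one | COc1c(O)c(C)c(CCCCCCCCCCBr)oc1=O | intermediate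
13 | 6-(10-bromodecyl)-3,4-dimethoxy-5-methyl-2H-pyran-2-one | COc1c(C)c(CCCCCCCCCCBr)oc(=O)c1OC | intermediate
14 | lehualide H, 6-[10-(acetylsulfanyl)decyl]-3,4-dimethoxy-5-methyl-2H-pyran-2-one | COc1c(C)c(CCCCCCCCCCSC(C)=O)oc(=O)c1OC | target

## Step count and risk assessment

Total: 8 steps. Longest linear sequence: 6 steps (steps 1, 2, 3, 6, 7, 8 from 11-bromoundecanoic acid 1). The malonyl branch (steps 4 and 5) joins at step 6.

**Step 6 (key step).** The most likely failures are:
- protodesilylation of 7 by the acid that the annulation itself releases, which erases the regiochemical information before C-acylation has taken place;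
- self-condensation of the methoxyketene derived from 10, or use of a dichloride that has partly decomposed on preparation;
- incomplete closure of the ring after the first acylation.

The fallback separates the two bond formations and does not need 10. It sets out from 7 and 8 and returns at 12. Diester 8 would be half-saponified (KOH, one equivalent, MeOH, 0 °C) to 2,3-dimethoxy-3-oxopropanoic acid F1 and converted with oxalyl chloride into methyl 3-chloro-2-methoxy-3-oxopropanoate F2. ZnCl2-mediated C-acylation of 7 with F2 in CH2Cl2, a Mukaiyama-type acylation of a silyl enol ether, would give methyl 15-bromo-2-methoxy-4-methyl-3,5-dioxopentadecanoate F3, with the regiochemistry still dictated by 7. DBU in warm toluene would then lactonise F3 with loss of methanol to 12, the standard closure of 3,5-dioxo esters to 4-hydroxy-2-pyranones.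

**Step 2.** Two processes threaten the vinyl ketone: conjugate addition of the liberated N,O-dimethylhydroxylamine to the enone during work-up, and polymerisation of the enone on concentration. The fallback forms the enone in the absence of any amine. It sets out from 3 and returns at 5. Reduction of 3 with i-Bu2AlH at −78 °C would give 11-bromoundecanal F4. Addition of 4 at −78 °C would give racemic 13-bromotridec-1-en-3-ol F5. Oxidation with Dess–Martin periodinane (or MnO2) would deliver 5, which would be carried directly into step 3.

**Step 3.** Competing 1,2-hydrosilylation of the carbonyl group, polymerisation of the enone before it is reduced, and hydrolysis of the enol ether during isolation are the concerns. The fallback reaches the same enol ether by alkene isomerisation, so that the position of the carbinol carbon defines the regiochemistry. It sets out from 5 and returns at 7. Reduction of 5 with NaBH4 and CeCl3·7H2O in MeOH (Luche conditions) would give 13-bromotridec-1-en-3-ol F5. Silylation with Et3SiCl and imidazole would give [(13-bromotridec-1-en-3-yl)oxy]triethylsilane F6. Isomerisation with hydrogen-activated [Ir(cod)(PMePh2)2]PF6 in THF would move the double bond into conjugation with oxygen and give 7, possibly together with (E)-[(13-bromotridec-2-en-3-yl)oxy]triethylsilane F7. Both isomers converge on 12 in step 6. F6 is also the product that a 1,2-hydrosilylation in step 3 would form, so material diverted that way could be recovered by the same isomerisation.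

**Step 7.** The alkylation of the ambident oxyanion may lose site selectivity by reaction through the C2 carbonyl oxygen, and the oxyanion of one molecule may be alkylated by the bromide terminus of another. The fallback avoids a long-lived free oxyanion and a basic medium. It sets out from 12 and returns at 13. Mitsunobu methylation with methanol, PPh3 and diisopropyl azodicarboxylate in THF is known to alkylate 4-hydroxy-2-pyranones at O4 under neutral conditions, in which the bromide is not activated. No new intermediate is involved.

## Further compounds

F1 | step 6 | 2,3-dimethoxy-3-oxopropanoic acid (monomethyl methoxymalonate, racemic) | COC(C(=O)O)C(=O)OC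
F2 | step 6 | methyl 3-chloro-2-methoxy-3-oxopropanoate (racemic) | COC(C(Cl)=O)C(=O)OC
F3 | step 6 | methyl 15-bromo-2-methoxy-4-methyl-3,5-dioxopentadecanoate (mixture of diastereomers) | COC(=O)C(OC)C(=O)C(C)C(=O)CCCCCCCCCCBr
F4 | step 2 | 11-bromoundecanal | O=CCCCCCCCCCCBr
F5 | step 2 | 13-bromotridec-1-en-3-ol (racemic) | C=CC(O)CCCCCCCCCCBr
F6 | step 3 | [(13-bromotridec-1-en-3-yl)oxy]triethylsilane (racemic) | C=CC(CCCCCCCCCCBr)O[Si](CC)(CC)CC
F7 | step 3 | (E)-[(13-bromotridec-2-en-3-yl)oxy]triethylsilane | C/C=C(\CCCCCCCCCCBr)O[Si](CC)(CC)CC
F0 | step 7 | none | none
A1 | alternative 1 | (Z)-2,3-dimethoxyprop-2-enoic acid | CO/C=C(\OC)C(=O)O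
A2 | alternative 1 | (E)-tert-butyldimethyl(tridec-9-en-11-yn-1-yloxy)silane | CC#C/C=C/CCCCCCCCO[Si](C)(C)C(C)(C)C
A3 | alternative 1 | 6-[(E)-10-(tert-butyldimethylsilyloxy)dec-1-en-1-yl]-3,4-dimethoxy-5-methyl-2H-pyran-2-one | COc1c(C)c(/C=C/CCCCCCCCO[Si](C)(C)C(C)(C)C)oc(=O)c1OC
A4 | alternative 2 | dimethyl squarate (3,4-dimethoxycyclobut-3-ene-1,2-dione) | COC1=C(OC)C(=O)C1=O
A5 | alternative 2 | 4-chloro-2,3-dimethoxy-4-methylcyclobut-2-en-1-one (racemic) | COC1=C(OC)C(C)(Cl)C1=O
A6 | alternative 2 | carbon monoxide | [C-]#[O+]
A7 | alternative 2 | dec-9-en-1-ylzinc bromide | C=CCCCCCCCC[Zn]Br
A8 | alternative 2 | 6-(dec-9-en-1-yl)-3,4-dimethoxy-5-methyl-2H-pyran-2-one | COc1c(C)c(CCCCCCCCC=C)oc(=O)c1OC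
A9 | alternative 2 | thioacetic acid | CC(=O)S
A10 | alternative 3 | methyl (Z)-3-[(methoxyacetyl)oxy]-2-methyltrideca-2,12-dienoate | COCC(=O)O/C(CCCCCCCCC=C)=C(/C)C(=O)OC
A11 | alternative 3 | 6-(dec-9-en-1-yl)-4-hydroxy-3-methoxy-5-methyl-2H-pyran-2-one | COc1c(O)c(C)c(CCCCCCCCC=C)oc1=O
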